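**The dusk tail.** Read the dusk run from 6.00 h on. In that run left-handed substrate averages 0.167 % of the charge as read, with 0.744 % as the upper end at two standard errors. In that run right-handed substrate reads near half of the charge.

in all of them: gas 32 mM (held)

| run | left-handed substrate | right-handed substrate | free catalyst | remark | time |
|---|---|---|---|---|---|
| dusk | 0.50 M | 0.50 M | 10 mol% | run made earlier |  |
| winter | 0.50 M | 0.50 M | 16 mol% | run made earlier |  |
| noon | 1 M | 1 M | 7.5 mol% | run made earlier |  |
| flask | 0.50 M | 0.50 M | 7.5 mol% |  | 20 h |

- dusk (time / h: right-handed substrate / %, left-handed substrate / %): 2.00: 49.2, 13.5; 6.00: 49.4, 0.2; 10.0: 49.8, 0.3; 15.0: 48.9, 0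
- winter (time / h: right-handed substrate / %, left-handed substrate / %): 1.33: 49.1, 14.8; 3.00: 51.4, 1.0; 6.00: 50.2, 0.7; 15.0: 49.8, 0
- noon (time / h: right-handed substrate / %, left-handed substrate / %): 4.00: 49.8, 4.1; 8.00: 49.5, 0; 12.0: 49.7, 0; 15.0: 49.5, 0.6

(scatter of a reading: 0.5 percentage points)

- free catalyst is single-handed; left-handed substrate and right-handed substrate are mirror images of each other, charged as a racemate, each of them at the stated concentration
- what was read earlier has a scatter of 0.5 percentage points, one standard deviation
- at the start none of the gas is in solution

- whether the excess of right-handed substrate over left-handed substrate among what is left of the two reaches 90 % by 20 h (no / yes)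
- the highest excess of right-handed substrate over left-handed substrate among what is left of the two up to 20 h

**Upper bound.** Suppose the catalyst outlasts the left-handed substrate. Then none remains, and the excess reaches 100 %.

**Lower bound.** Now suppose the dusk tail is real and the catalyst dies first. Let the left-handed fraction fall at k × fraction × catalyst, while catalyst decays exponentially at rate d. Integrating to the end gives ln(start fraction / end fraction) = (k/d) × catalyst charged. Call k/d the reach. Dusk gives 114 /M, or 84.2 /M from the worst tail.

**Noon check.** On the noon run, the reach predicts 0.00962 % left. The readings from 8.00 h on average 0.200 %, within scatter.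

**My bracket.** This flask has half the noon catalyst concentration. The worst reach leaves 2.13 %, an excess of 91.8 %. The central reach leaves 0.694 %, an excess of 97.3 %.

**The forecast.** It says yes, with a top of 99.5 %, inside my bracket but higher than my central figure: “Once the left-handed substrate is gone, the excess approaches 100%.”

**The result.** The answer is yes: this flask passes 90 % at 5.32 h and tops out at 96.9 %, inside the bracket.

    free catalyst + left-handed substrate ⇌ catalyst intermediate A (K = 48.0 /M, k = 1.01 /M/s)
    free catalyst + right-handed substrate ⇌ catalyst intermediate B (K = 0.590 /M, k = 0.342 /M/s)
    reagent + catalyst intermediate A → free catalyst + left-handed product (k = 0.0775 /M/s)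
    reagent + catalyst intermediate B → free catalyst + right-handed product (k = 0.00528 /M/s)
    free catalyst ⇌ dormant form (K = 4.50, k = 0.00440 /s)
    gas ⇌ reagent, rate k6*(csat - [reagent]) (kL = 0.00459 /s)
    free catalyst → spent catalyst (k = 7.94 × 10⁻⁴ /s)

**The end state.** This flask holds 0.779 % left-handed substrate at 20.0 h, against the 0.694 % the central reach gave. At that time in this flask, free catalyst still binds left-handed substrate 9.9 times as fast as it dies, counting the forward step alone. Yet in this flask spent catalyst, the product of deactivation, already stands at 99.9 % of the catalyst charged.

All runs come from a simulation with made-up constants, noise included.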